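The side chain is disconnected at C5'–C6' (numbering from the benzene-1,3-diol ring), inside the unfunctionalised heptamethylene tether between the aromatic ring and the C8'=C9' Z-alkene. The key step is a copper-catalysed sp3–sp3 coupling of a 5-arylpentyl Grignard reagent with a primary homoallylic tosylate. It exploits the fact that C6' is a primary carbon two atoms from C8': the complete C6'–C17' segment, carrying the (S)-carbinol C12' and both Z-alkenes, is attached in one operation. The tosylate comes from a glutamic-acid-derived lactone by (Z)-alkenylcuprate displacement and a Z-selective lactol Wittig reaction; the Grignard reagent comes from MOM-protected 5-bromoresorcinol and 1,5-dibromopentane.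

Key step: step 8

Remark: the stereocentre C12' of the target is S; tosylate 8 is taken as the catalogue (S)-enantiomer derived from L-glutamic acid, and its stereocentre is carried through unchanged.

Step 1
Reactants: 1 5-bromobenzene-1,3-diol
Product: 2 1-bromo-3,5-bis(methoxymethoxy)benzene
Conditions: MOMCl, i-Pr2NEt, CH2Cl2, 0 °C → rt
Reagents that add atoms: chloromethyl methyl ether, COCCl
Why: O-alkylation of both phenols by the reactive α-chloro ether (MOM protection) should proceed cleanly, the aryl bromide being inert.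

Step 2
Reactants: 2 1-bromo-3,5-bis(methoxymethoxy)benzene; 3 1,5-dibromopentane
Product: 5 1-(5-bromopentyl)-3,5-bis(methoxymethoxy)benzene, via arylmagnesium bromide 4 (not isolated)
Conditions: Mg, THF, reflux; then 3 (4 equiv), Li2CuCl4 (3 mol %), THF, −10 °C → rt
Reagents that add atoms: none
Why: Grignard formation followed by Kochi-type copper-catalysed aryl–alkyl coupling with a primary bromide should give the monoarylated product, the excess of dibromide suppressing double arylation.

Step 3
Reactants: 6 ethyllithium; 7 acetylene; 8 [(2S)-5-oxooxolan-2-yl]methyl 4-methylbenzenesulfonate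
Product: 10 (5S)-5-[(2Z)-pent-2-en-1-yl]oxolan-2-one, via lithium di[(Z)-but-1-enyl]cuprate 9 (not isolated)
Conditions: EtLi, CuI, Et2O, −40 °C; HC≡CH, −50 → −25 °C; then 8, THF, −40 → 0 °C; aq. NH4Cl
Reagents that add atoms: none
Why: Normant syn-carbocupration of acetylene by Et2CuLi sets the Z geometry, and cuprate SN2 displacement of the primary tosylate should proceed with retention at the alkenyl carbon and without touching the adjacent stereocentre (chiral pool, descriptor stays S) or the lactone carbonyl at low temperature.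

Step 4
Reactants: 10 (5S)-5-[(2Z)-pent-2-en-1-yl]oxolan-2-one
Product: 11 (5S)-5-[(2Z)-pent-2-en-1-yl]oxolan-2-ol (anomer mixture)
Conditions: DIBAL-H (1.1 equiv), CH2Cl2, −78 °C; Rochelle salt
Reagents that add atoms: none
Why: Partial reduction of a γ-lactone by DIBAL-H should stop at the lactol because the tetrahedral aluminate is stable at −78 °C.

Step 5
Reactants: 12 (3-bromopropoxy)(tert-butyl)dimethylsilane; 13 triphenylphosphine
Product: 14 {3-[(tert-butyldimethylsilyl)oxy]propyl}triphenylphosphonium bromide
Conditions: MeCN, reflux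
Reagents that add atoms: none
Why: SN2 quaternisation of triphenylphosphine by a primary bromide is a standard phosphonium salt synthesis.

Step 6
Reactants: 11 (5S)-5-[(2Z)-pent-2-en-1-yl]oxolan-2-ol; 14 {3-[(tert-butyldimethylsilyl)oxy]propyl}triphenylphosphonium bromide
Product: 17 (3Z,7S,9Z)-dodeca-3,9-diene-1,7-diol, via phosphonium ylide 15 (not isolated), via TBS ether alcohol 16 (not isolated)
Conditions: 14 (2.5 equiv), NaHMDS (2.4 equiv), THF, 0 °C; then 11, −78 °C → rt; aq. NH4Cl; then HCl (cat.), MeOH, rt
Reagents that add atoms: none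
Why: Wittig reaction of the lactol (through its open hydroxy aldehyde) with a non-stabilised, lithium-free ylide should give the Z-alkene via the kinetic cis-oxaphosphetane, and acid methanolysis then removes the primary TBS ether.

Step 7
Reactants: 17 (3Z,7S,9Z)-dodeca-3,9-diene-1,7-diol
Product: 19 (3Z,7S,9Z)-7-[(triethylsilyl)oxy]dodeca-3,9-dien-1-yl 4-methylbenzenesulfonate, via monotosylate 18 (not isolated)
Conditions: TsCl (1.05 equiv), pyridine, CH2Cl2, 0 °C; then TESCl (1.3 equiv), 0 °C → rt
Reagents that add atoms: p-toluenesulfonyl chloride, Cc1ccc(cc1)S(Cl)(=O)=O; chlorotriethylsilane, CC[Si](Cl)(CC)CC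
Why: Sulfonylation should be much faster at the unhindered primary hydroxyl than at the secondary one, and the remaining secondary hydroxyl is then silylated in the same flask.

Step 8
Reactants: 5 1-(5-bromopentyl)-3,5-bis(methoxymethoxy)benzene; 19 (3Z,7S,9Z)-7-[(triethylsilyl)oxy]dodeca-3,9-dien-1-yl 4-methylbenzenesulfonate
Product: 21 1,3-bis(methoxymethoxy)-5-[(8Z,12S,14Z)-12-[(triethylsilyl)oxy]heptadeca-8,14-dien-1-yl]benzene, via alkylmagnesium bromide 20 (not isolated)
Conditions: 5, Mg, THF, 45 °C; then 19, Li2CuCl4 (5 mol %), THF, −78 °C → rt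
Reagents that add atoms: none
Why: The Grignard reagent transmetalates to copper to give an alkylcuprate that attacks the primary C–OTs carbon (C6') in an SN2-type oxidative addition, and reductive elimination from the Cu(III) dialkyl forms the C5'–C6' bond and regenerates the catalyst. The closest known reaction type is the Kochi/Fouquet–Schlosser Li2CuCl4-catalysed coupling of alkyl Grignard reagents with primary tosylates, a standard way of assembling (Z)-alkenyl chains. No ring is closed and no stereocentre is created; C12' (S) is remote from the reacting carbon and its oxygen is masked as the TES ether, and both Z-alkenes are spectators toward organocopper(I) at low temperature. The selectivity needed is substitution at C6' over E2 elimination toward the C6'=C7'–C8'=C9' diene and over attack at sulfur, which the unhindered primary tosylate, the soft cuprate nucleophile and the low temperature should secure. The MOM ethers tolerate the Grignard reagent, so the whole C17 chain should be in place after this single operation.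

Step 9
Reactants: 21 1,3-bis(methoxymethoxy)-5-[(8Z,12S,14Z)-12-[(triethylsilyl)oxy]heptadeca-8,14-dien-1-yl]benzene
Product: 22 5-[(8Z,12S,14Z)-12-hydroxyheptadeca-8,14-dien-1-yl]benzene-1,3-diol
Conditions: HCl (cat.), MeOH, 45 °C
Reagents that add atoms: none
Why: Acid-catalysed transacetalisation of the two aryl MOM ethers to methanol and solvolysis of the TES ether should release the triol, the isolated Z-alkenes and the secondary alcohol being inert to dilute methanolic HCl.

Compound list
1 | 5-bromobenzene-1,3-diol | Oc1cc(O)cc(Br)c1 | starting material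
2 | 1-bromo-3,5-bis(methoxymethoxy)benzene | COCOc1cc(Br)cc(OCOC)c1 | intermediate
3 | 1,5-dibromopentane | BrCCCCCBr | starting material
4 | [3,5-bis(methoxymethoxy)phenyl]magnesium bromide | COCOc1cc([Mg]Br)cc(OCOC)c1 | intermediate
5 | 1-(5-bromopentyl)-3,5-bis(methoxymethoxy)benzene | COCOc1cc(CCCCCBr)cc(OCOC)c1 | intermediate
6 | ethyllithium | [Li]CC | starting material
7 | acetylene | C#C | starting material
8 | [(2S)-5-oxooxolan-2-yl]methyl 4-methylbenzenesulfonate | Cc1ccc(cc1)S(=O)(=O)OC[C@@H]1CCC(=O)O1 | starting material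
9 | lithium di[(Z)-but-1-enyl]cuprate | [Li+].CC/C=C\[Cu-]/C=C\CC | intermediate
10 | (5S)-5-[(2Z)-pent-2-en-1-yl]oxolan-2-one | CC/C=C\C[C@@H]1CCC(=O)O1 | intermediate
11 | (5S)-5-[(2Z)-pent-2-en-1-yl]oxolan-2-ol | CC/C=C\C[C@@H]1CCC(O)O1 | intermediate
12 | (3-bromopropoxy)(tert-butyl)dimethylsilane | CC(C)(C)[Si](C)(C)OCCCBr | starting material
13 | triphenylphosphine | c1ccc(cc1)P(c1ccccc1)c1ccccc1 | starting material
14 | {3-[(tert-butyldimethylsilyl)oxy]propyl}triphenylphosphonium bromide | CC(C)(C)[Si](C)(C)OCCC[P+](c1ccccc1)(c1ccccc1)c1ccccc1.[Br-] | intermediate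
15 | {3-[(tert-butyldimethylsilyl)oxy]propylidene}triphenylphosphorane | CC(C)(C)[Si](C)(C)OCCC=P(c1ccccc1)(c1ccccc1)c1ccccc1 | intermediate
16 | (3Z,7S,9Z)-1-[(tert-butyldimethylsilyl)oxy]dodeca-3,9-dien-7-ol | CC/C=C\C[C@@H](O)CC/C=C\CCO[Si](C)(C)C(C)(C)C | intermediate
17 | (3Z,7S,9Z)-dodeca-3,9-diene-1,7-diol | CC/C=C\C[C@@H](O)CC/C=C\CCO | intermediate
18 | (3Z,7S,9Z)-7-hydroxydodeca-3,9-dien-1-yl 4-methylbenzenesulfonate | CC/C=C\C[C@@H](O)CC/C=C\CCOS(=O)(=O)c1ccc(C)cc1 | intermediate
19 | (3Z,7S,9Z)-7-[(triethylsilyl)oxy]dodeca-3,9-dien-1-yl 4-methylbenzenesulfonate | CC/C=C\C[C@@H](O[Si](CC)(CC)CC)CC/C=C\CCOS(=O)(=O)c1ccc(C)cc1 | intermediate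
20 | {5-[3,5-bis(methoxymethoxy)phenyl]pentyl}magnesium bromide | COCOc1cc(CCCCC[Mg]Br)cc(OCOC)c1 | intermediate
21 | 1,3-bis(methoxymethoxy)-5-[(8Z,12S,14Z)-12-[(triethylsilyl)oxy]heptadeca-8,14-dien-1-yl]benzene | CC/C=C\C[C@@H](O[Si](CC)(CC)CC)CC/C=C\CCCCCCCc1cc(OCOC)cc(OCOC)c1 | intermediate
22 | 5-[(8Z,12S,14Z)-12-hydroxyheptadeca-8,14-dien-1-yl]benzene-1,3-diol | CC/C=C\C[C@@H](O)CC/C=C\CCCCCCCc1cc(O)cc(O)c1 | target

Total step count: 9. Longest linear sequence: 6 steps (8 → 10 → 11 → 17 → 19 → 21 → 22; steps 3, 4, 6, 7, 8, 9).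

Steps most likely to fail

Step 8 (key step). The basic Grignard reagent may cause β-elimination of the homoallylic tosylate toward the conjugated diene, or Wurtz-type homocoupling may outrun cross-coupling. The fallback forms the same C5'–C6' bond by sulfonyl carbanion alkylation and sets out from 19 and 5. Sodium benzenesulfinate (DMF, 60 °C) should convert 19 into (3Z,7S,9Z)-1-(phenylsulfonyl)-7-[(triethylsilyl)oxy]dodeca-3,9-diene F3. Deprotonation (n-BuLi, THF/DMPU, −78 °C) and alkylation with bromide 5 should give 1,3-bis(methoxymethoxy)-5-[(8Z,12S,14Z)-6-(phenylsulfonyl)-12-[(triethylsilyl)oxy]heptadeca-8,14-dien-1-yl]benzene F4 as a mixture of C6' epimers. Reductive desulfonylation (Na/Hg, Na2HPO4, MeOH/THF, −20 °C) removes the sulfonyl group and the extra stereocentre, and the route is rejoined at 21.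

Step 3. Transfer of the alkenyl ligand to the β-oxygenated, deactivated tosylate may be slow, leaving time for cuprate decomposition or attack on the lactone carbonyl. The fallback replaces the tosylate displacement by an epoxide opening and sets out from 8. NaOMe in MeOH (0 °C) should open the lactone and close the alkoxide onto the tosylate to give methyl (4S)-4,5-epoxypentanoate F1. Cuprate 9 (Et2O, −30 °C) should open the epoxide at its terminal carbon to give methyl (4S,6Z)-4-hydroxynon-6-enoate F2. Lactonisation (TsOH cat., CH2Cl2) rejoins the route at 10.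

Step 7. Sulfonylation may not discriminate fully between the primary and the secondary hydroxyl, or the primary tosylate may be displaced by chloride during the silylation stage. The fallback differentiates the two oxygens by orthogonal protection instead of kinetic selectivity and sets out from 16, isolated by omitting the methanolysis of step 6. MOMCl/i-Pr2NEt should give tert-butyl{[(3Z,7S,9Z)-7-(methoxymethoxy)dodeca-3,9-dien-1-yl]oxy}dimethylsilane F5. TBAF (THF) should release (3Z,7S,9Z)-7-(methoxymethoxy)dodeca-3,9-dien-1-ol F6, and TsCl/pyridine should give (3Z,7S,9Z)-7-(methoxymethoxy)dodeca-3,9-dien-1-yl 4-methylbenzenesulfonate F7. Coupling with Grignard reagent 20 under the conditions of step 8 should give 1,3-bis(methoxymethoxy)-5-[(8Z,12S,14Z)-12-(methoxymethoxy)heptadeca-8,14-dien-1-yl]benzene F8. Methanolic HCl as in step 9 (slightly more forcing for the alkyl MOM ether) rejoins the route at 22.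

Further compounds
F1 | step 3 | methyl (4S)-4,5-epoxypentanoate | COC(=O)CC[C@H]1CO1
F2 | step 3 | methyl (4S,6Z)-4-hydroxynon-6-enoate | CC/C=C\C[C@@H](O)CCC(=O)OC
F3 | step 8 | (3Z,7S,9Z)-1-(phenylsulfonyl)-7-[(triethylsilyl)oxy]dodeca-3,9-diene | CC/C=C\C[C@@H](O[Si](CC)(CC)CC)CC/C=C\CCS(=O)(=O)c1ccccc1
F4 | step 8 | 1,3-bis(methoxymethoxy)-5-[(8Z,12S,14Z)-6-(phenylsulfonyl)-12-[(triethylsilyl)oxy]heptadeca-8,14-dien-1-yl]benzene | CC/C=C\C[C@@H](O[Si](CC)(CC)CC)CC/C=C\CC(CCCCCc1cc(OCOC)cc(OCOC)c1)S(=O)(=O)c1ccccc1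
F5 | step 7 | tert-butyl{[(3Z,7S,9Z)-7-(methoxymethoxy)dodeca-3,9-dien-1-yl]oxy}dimethylsilane | CC/C=C\C[C@@H](OCOC)CC/C=C\CCO[Si](C)(C)C(C)(C)C
F6 | step 7 | (3Z,7S,9Z)-7-(methoxymethoxy)dodeca-3,9-dien-1-ol | CC/C=C\C[C@@H](OCOC)CC/C=C\CCO
F7 | step 7 | (3Z,7S,9Z)-7-(methoxymethoxy)dodeca-3,9-dien-1-yl 4-methylbenzenesulfonate | CC/C=C\C[C@@H](OCOC)CC/C=C\CCOS(=O)(=O)c1ccc(C)cc1
F8 | step 7 | 1,3-bis(methoxymethoxy)-5-[(8Z,12S,14Z)-12-(methoxymethoxy)heptadeca-8,14-dien-1-yl]benzene | CC/C=C\C[C@@H](OCOC)CC/C=C\CCCCCCCc1cc(OCOC)cc(OCOC)c1
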